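(The earlier runs and the new flask are simulated with constants of no real substance; scatter was added.)

I want one ratio for spring: Z made per equivalent of E spent, with E counted in units of the G charged.

in all of them: G 0.30 M

| charge | E | remark | time |
|---|---|---|---|
| blue | 0.17 M | run made earlier |  |
| grey | 0.38 M | run made earlier |  |
| spring | 0.300 M |  | 50 min |
| noon | 0.150 M |  | 50 min |

- blue (time / min: Z / %, J / %): 4.00: 10, 23; 12.0: 10, 34; 25.0: 17, 33; 40.0: 12, 37
- grey (time / min: Z / %, J / %): 3.00: 19, 36; 6.00: 20, 44; 15.0: 25, 52; 40.0: 23, 49

(each reading ± 2 percentage points)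

- which of these holds the largest part of the G at the end of spring (G / X / Z / J)
- which of these holds the largest part of the G at the end of noon (G / X / Z / J)
- amount of Z at the end of spring, in percent of the G charged

- a reading or a percentage of J counts all its forms, free or not

In blue, E is the limiting reagent. J plus Z reads 44.0% after 12.0 min and 49.0% after 40.0 min, so I count its E as spent. Z averages 13.0% over those last three readings, which gives 0.229, my Z per E spent.

Grey's last two readings average 24.0%. Dividing by its whole charge gives 0.189, a floor for that run, since some of its E may be unspent. I assume the ratio falls as the E charge rises, and spring's charge lies between the two . So spring's Z lies between 18.9% and 22.9%. Grey's plateau is a looser ceiling. With a scatter of 2 percentage points I can go no tighter by hand, and I commit to the middle, 20.9%.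

The forecast, working from “about 2.3:1 J:Z”, names J for spring and G for noon, with Z at 23%. That is my upper bound, above my middle.

Spring ends with J largest at 51.0%, noon with G largest at 53.8%, and Z in spring is 22.3%, inside the bracket .

    G + E → J (k = 0.0143 M⁻¹ s⁻¹)
    E + Z → X (k = 1.76 × 10⁻⁴ M⁻¹ s⁻¹)
    E + J → Q (k = 0.00854 M⁻¹ s⁻¹)
    E + J → X (k = 0.0192 M⁻¹ s⁻¹)
    D ⇌ J, rate k5*(cs5 - [J]) while solid is left; crystals form when [J] > cs5 (solubility = 12.0 mM, k = 0.127 s⁻¹)
    G + E → Z (k = 0.00506 M⁻¹ s⁻¹)

For Z, spring has come to rest: E stands at 0.72% of its charge, and ten times the time leaves Z at 22.4%, while G moves from 13.7% to 13.2%. The ratio in spring comes to 0.225. Spring stopped at 20 min still holds 6.5% of its E, so my ratio read from blue, 0.229, gives Z of 21.4%; the flask has 21.2%.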